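## Retrosynthetic overview

The strategy rests on the bare E-CH=CH unit (Cα, Cβ) between the ketone carbon on C1' of ring A (the acyl-bearing ring) and C1 of ring B (the phenyl ring). Both flanking bonds, C(=O)–Cα and Cβ–C1 of ring B, are cut, leading back to a ring A aroyl chloride, (E)-1,2-bis(tributylstannyl)ethene and iodobenzene, joined by two Stille couplings in one flask under neutral conditions.
The three phenols travel as acetates so that the C2' oxygen cannot add to the enone. They come off in the last step.
The carboxyl carbon on C1' comes from formylation and oxidation of 2-(2-hydroxybenzyl)-5-methoxyresorcinol. Its two free ring A carbons are related by a mirror plane, so no C3'/C5' regiochemical question arises.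
The ring A–CH2–ring C link (ring C is the hydroxybenzyl ring) comes from directed lithiation of bis-MOM 5-methoxyresorcinol between its two OMOM groups, addition to MOM-protected salicylaldehyde, and ionic deoxygenation.
No ring is formed at any stage: rings A, B and C are all bought as benzene rings.

Key step: step 9

Assumption: carbinol 7 forms as a racemate. This is immaterial, because its stereocentre is erased in step 4 and the target has only the E alkene as a stereochemical element.

## Route

Step 1
Reactants: 1 5-methoxyresorcinol (5-methoxybenzene-1,3-diol)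
Product: 2 1-methoxy-3,5-bis(methoxymethoxy)benzene
Conditions: MOMCl (2.5 equiv), i-Pr2NEt (3 equiv), CH2Cl2, 0 °C → rt
Reagents that add atoms: chloromethyl methyl ether (MOMCl), COCCl
Why: Williamson-type O-alkylation of both phenols by the very reactive α-chloro ether is fast under a mild amine base, and the OMOM groups it installs are the directing groups needed in step 3.

Step 2
Reactants: 3 salicylaldehyde
Product: 4 2-(methoxymethoxy)benzaldehyde
Conditions: MOMCl (1.3 equiv), i-Pr2NEt (1.5 equiv), CH2Cl2, 0 °C → rt
Reagents that add atoms: chloromethyl methyl ether (MOMCl), COCCl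
Why: The same Williamson-type O-alkylation masks the acidic phenol as a base-stable acetal, so the aldehyde consumes only one equivalent of aryllithium in step 3.

Step 3
Reactants: 2 1-methoxy-3,5-bis(methoxymethoxy)benzene; 4 2-(methoxymethoxy)benzaldehyde
Product: 7 (±)-[4-methoxy-2,6-bis(methoxymethoxy)phenyl][2-(methoxymethoxy)phenyl]methanol, via aryllithium 5 (not isolated), via lithium alkoxide 6 (not isolated)
Conditions: n-BuLi (1.1 equiv), THF, 0 °C, 1 h; then 4, −78 → 0 °C; H2O
Reagents that add atoms: none
Why: Directed ortho-metalation followed by 1,2-addition to an aldehyde: C2 of 2 lies between two chelating OMOM groups, which direct much better than OMe, so it should be lithiated in preference to C4/C6, and the new carbinol centre forms as a racemate that is erased in step 4.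

Step 4
Reactants: 7 (±)-[4-methoxy-2,6-bis(methoxymethoxy)phenyl][2-(methoxymethoxy)phenyl]methanol
Product: 9 2-(2-hydroxybenzyl)-5-methoxybenzene-1,3-diol, via tris-MOM diarylmethane 8 (not isolated)
Conditions: Et3SiH (1.5 equiv), CF3CO2H (5 equiv), CH2Cl2, −20 → 0 °C; evaporate; then HCl (1 M), MeOH, 40 °C
Reagents that add atoms: none
Why: Ionic hydrogenation (acid ionises the carbinol to a benzhydryl cation stabilised by four oxygen donors and Et3SiH delivers hydride irreversibly) is followed by acid-catalysed acetal exchange with methanol, which carries off the MOM groups as dimethoxymethane, so any MOM loss in the first stage is harmless.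

Step 5
Reactants: 9 2-(2-hydroxybenzyl)-5-methoxybenzene-1,3-diol
Product: 11 2,4-dihydroxy-3-(2-hydroxybenzyl)-6-methoxybenzaldehyde, via aryl iminium chloride 10 (not isolated)
Conditions: POCl3 (1.2 equiv) and DMF premixed at 0 °C, MeCN; then 9, 0 °C → rt; then H2O, 40 °C
Reagents that add atoms: N,N-dimethylformamide, CN(C)C=O; water, O
Why: Vilsmeier–Haack formylation: the two open ring A positions of 9 are equivalent by symmetry and give the same aldehyde, ring C with its single donor cannot compete, the first formyl group deactivates ring A against a second attack, and premixing the reagent keeps free POCl3 away from the two neighbouring phenols.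

Step 6
Reactants: 11 2,4-dihydroxy-3-(2-hydroxybenzyl)-6-methoxybenzaldehyde
Product: 12 2,4-diacetoxy-3-(2-acetoxybenzyl)-6-methoxybenzaldehyde
Conditions: Ac2O (5 equiv), pyridine, DMAP (cat.), CH2Cl2, 0 °C → rt
Reagents that add atoms: acetic anhydride, CC(=O)OC(C)=O
Why: DMAP-catalysed acylation esterifies all three phenols, including the hydrogen-bonded C2 hydroxyl, and acetates are chosen because they tolerate chlorite, oxalyl chloride and neutral palladium catalysis, as the stability of acetylsalicyloyl chloride indicates.

Step 7
Reactants: 12 2,4-diacetoxy-3-(2-acetoxybenzyl)-6-methoxybenzaldehyde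
Product: 13 2,4-diacetoxy-3-(2-acetoxybenzyl)-6-methoxybenzoic acid
Conditions: NaClO2, NaH2PO4, 2-methyl-2-butene, t-BuOH/THF/H2O, 0 °C → rt
Reagents that add atoms: NaClO2 (sodium chlorite), [Na+].[O-]Cl=O
Why: Pinnick oxidation at about pH 4 turns hindered aromatic aldehydes into acids without touching aryl acetates, 2-methyl-2-butene takes up HOCl before it can chlorinate C5 of ring A, and reaching the acid with its phenols already acetylated avoids the free 2,4-dihydroxy-6-methoxybenzoic acid, which would lose CO2 easily.

Step 8
Reactants: 13 2,4-diacetoxy-3-(2-acetoxybenzyl)-6-methoxybenzoic acid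
Product: 14 2,4-diacetoxy-3-(2-acetoxybenzyl)-6-methoxybenzoyl chloride
Conditions: (COCl)2 (1.5 equiv), DMF (cat.), CH2Cl2, 0 °C → rt; evaporate, strip twice with toluene, use at once
Reagents that add atoms: oxalyl chloride, O=C(Cl)C(=O)Cl
Why: Acid chloride formation through catalytic Vilsmeier-type activation by DMF runs at or below room temperature with only gaseous by-products, and stripping with toluene removes HCl that would otherwise protodestannylate 15 in step 9.

Step 9
Reactants: 14 2,4-diacetoxy-3-(2-acetoxybenzyl)-6-methoxybenzoyl chloride; 15 (E)-1,2-bis(tributylstannyl)ethene; 16 iodobenzene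
Product: 18 (E)-1-[2,4-diacetoxy-3-(2-acetoxybenzyl)-6-methoxyphenyl]-3-phenylprop-2-en-1-one, via β-stannyl enone 17 (not isolated)
Conditions: Pd(PPh3)4 (5 mol %), 15 (1.1 equiv), toluene, 55 °C, argon, until 14 is consumed; then 16 (1.5 equiv), CuI (20 mol %), DMF, 60 °C
Reagents that add atoms: none
Why: Two Stille couplings are run on one two-carbon bis-stannane: 14 adds oxidatively to zerovalent palladium to give an aroylpalladium chloride (divalent palladium), one vinyl–tin bond of 15 transmetalates, and reductive elimination forges C(=O)–Cα to give 17 with the E geometry retained. The closest known reactions are the palladium-catalysed acylation of (E)-1,2-bis(tributylstannyl)ethene to E β-stannyl enones and the CuI-accelerated Stille arylation of such enones, here run one after the other in the same flask. The step needs mono-acylation, and the substrate secures it, because the tin left in 17 sits on a carbon conjugated to the ketone and transmetalates far more slowly than electron-rich 15, which is also kept in slight excess. Once 14 is gone, 16 adds to zerovalent palladium, CuI takes up free PPh3 and relays the vinyl group from tin, and reductive elimination forms Cβ–C1 of ring B, again with retention. No ring is closed and no stereocentre is created, so the only stereochemical element, the E alkene, is carried over from 15. A bath at or below 60 °C holds back CO loss from the di-ortho-substituted aroylpalladium species, toluene avoids acylative cleavage of an ether solvent, and the neutral medium leaves untouched the three acetates that keep the C2' oxygen from adding to the enone.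

Step 10
Reactants: 18 (E)-1-[2,4-diacetoxy-3-(2-acetoxybenzyl)-6-methoxyphenyl]-3-phenylprop-2-en-1-one
Product: 20 (E)-1-[2,4-dihydroxy-3-(2-hydroxybenzyl)-6-methoxyphenyl]-3-phenylprop-2-en-1-one (target), via potassium phenolate 19 (not isolated)
Conditions: K2CO3 (4 equiv), degassed MeOH, 0 °C → rt; then poured into ice-cold 1 M HCl (pH 3–4)
Reagents that add atoms: none
Why: Base-catalysed transesterification (Zemplén-type methanolysis) cleaves aryl acetates quickly, the freed C4' phenol is held as its potassium salt 19, whose charge is delocalised into the enone and so disfavours oxa-Michael closure to the flavanone, and cold acidification should give the hydrogen-bonded 2'-hydroxychalcone with the thermodynamically preferred E alkene unchanged.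

## Compound list

1 | 5-methoxyresorcinol | COc1cc(O)cc(O)c1 | starting material
2 | 1-methoxy-3,5-bis(methoxymethoxy)benzene | COCOc1cc(OC)cc(OCOC)c1 | intermediate
3 | salicylaldehyde | O=Cc1ccccc1O | starting material
4 | 2-(methoxymethoxy)benzaldehyde | COCOc1ccccc1C=O | intermediate
5 | [4-methoxy-2,6-bis(methoxymethoxy)phenyl]lithium | [Li]c1c(OCOC)cc(OC)cc1OCOC | intermediate
6 | lithium alkoxide of 7 (racemic) | [Li+].COCOc1cc(OC)cc(OCOC)c1C([O-])c1ccccc1OCOC | intermediate
7 | (±)-[4-methoxy-2,6-bis(methoxymethoxy)phenyl][2-(methoxymethoxy)phenyl]methanol | COCOc1cc(OC)cc(OCOC)c1C(O)c1ccccc1OCOC | intermediate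
8 | 5-methoxy-1,3-bis(methoxymethoxy)-2-[2-(methoxymethoxy)benzyl]benzene | COCOc1cc(OC)cc(OCOC)c1Cc1ccccc1OCOC | intermediate
9 | 2-(2-hydroxybenzyl)-5-methoxybenzene-1,3-diol | COc1cc(O)c(Cc2ccccc2O)c(O)c1 | intermediate
10 | [2,4-dihydroxy-3-(2-hydroxybenzyl)-6-methoxybenzylidene]dimethyliminium chloride | COc1cc(O)c(Cc2ccccc2O)c(O)c1C=[N+](C)C.[Cl-] | intermediate
11 | 2,4-dihydroxy-3-(2-hydroxybenzyl)-6-methoxybenzaldehyde | COc1cc(O)c(Cc2ccccc2O)c(O)c1C=O | intermediate
12 | 2,4-diacetoxy-3-(2-acetoxybenzyl)-6-methoxybenzaldehyde | COc1cc(OC(C)=O)c(Cc2ccccc2OC(C)=O)c(OC(C)=O)c1C=O | intermediate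
13 | 2,4-diacetoxy-3-(2-acetoxybenzyl)-6-methoxybenzoic acid | COc1cc(OC(C)=O)c(Cc2ccccc2OC(C)=O)c(OC(C)=O)c1C(=O)O | intermediate
14 | 2,4-diacetoxy-3-(2-acetoxybenzyl)-6-methoxybenzoyl chloride | COc1cc(OC(C)=O)c(Cc2ccccc2OC(C)=O)c(OC(C)=O)c1C(=O)Cl | intermediate
15 | (E)-1,2-bis(tributylstannyl)ethene | CCCC[Sn](CCCC)(CCCC)/C=C/[Sn](CCCC)(CCCC)CCCC | starting material
16 | iodobenzene | Ic1ccccc1 | starting material
17 | (E)-1-[2,4-diacetoxy-3-(2-acetoxybenzyl)-6-methoxyphenyl]-3-(tributylstannyl)prop-2-en-1-one | COc1cc(OC(C)=O)c(Cc2ccccc2OC(C)=O)c(OC(C)=O)c1C(=O)/C=C/[Sn](CCCC)(CCCC)CCCC | intermediate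
18 | (E)-1-[2,4-diacetoxy-3-(2-acetoxybenzyl)-6-methoxyphenyl]-3-phenylprop-2-en-1-one | COc1cc(OC(C)=O)c(Cc2ccccc2OC(C)=O)c(OC(C)=O)c1C(=O)/C=C/c1ccccc1 | intermediate
19 | potassium C4' phenolate of 20 | [K+].COc1cc([O-])c(Cc2ccccc2O)c(O)c1C(=O)/C=C/c1ccccc1 | intermediate
20 | (E)-1-[2,4-dihydroxy-3-(2-hydroxybenzyl)-6-methoxyphenyl]-3-phenylprop-2-en-1-one (CID26249303) | COc1cc(O)c(Cc2ccccc2O)c(O)c1C(=O)/C=C/c1ccccc1 | target

## Step count and risks

Total step count: 10.
Longest linear sequence: 9 steps (1 → 2 → 7 → 9 → 11 → 12 → 13 → 14 → 18 → 20). Step 2 lies on a side branch.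

**Step 9.**
- In the second stage, tin-to-palladium transfer from the electron-poor vinylstannane may be so slow that protodestannylation and homocoupling take over.
- In the first stage, a second acylation or loss of CO from the hindered aroylpalladium species may intrude.
- The fallback inverts the order of the two bond formations, so the weak nucleophile 17 is never needed. It sets out from 15 and 16.
- Stille mono-arylation of 15 (threefold excess, Pd(PPh3)4, toluene, 80 °C) should give (E)-tributyl(2-phenylethenyl)stannane F1, which is isolated and freed of surplus 15.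
- The electron-rich styrylstannane F1 is then acylated with 14 (PdCl2(PPh3)2, toluene, 50 °C). This can run under 1 atm CO to suppress decarbonylation, which is permissible because no aryl iodide is present any longer.
- The fallback comes back to the route at 18.

**Step 10.**
- The freed C2' phenol may close onto Cβ (chalcone–flavanone isomerisation) during methanolysis or acidification, or methoxide may add to the enone.
- The fallback passes through the flavanone on purpose. It sets out from 18.
- HCl in refluxing MeOH removes the acetates and lets the oxa-Michael closure run on to (±)-7-hydroxy-8-(2-hydroxybenzyl)-5-methoxyflavanone F2, which is purified by crystallisation.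
- Brief exposure of F2 to concentrated aqueous KOH opens the pyranone ring by E1cB elimination to the chalcone polyphenolate.
- Rapid pouring into ice-cold HCl comes back to the route at 20.

**Step 4.**
- The benzhydryl cation may be captured by the electron-rich ring A of a second molecule (Friedel–Crafts oligomerisation).
- The unacylated ring A may also be bridged by the formaldehyde equivalent released on MOM cleavage.
- The fallback installs the formyl group before deprotection, so ring A is already deactivated when the MOM groups leave. It sets out from 7.
- Neutral hydrogenolysis (H2, Pd/C, EtOAc/EtOH) gives 8, now isolated.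
- NBS in MeCN at 0 °C brominates one of the two equivalent ring A positions to give 2-bromo-1-methoxy-3,5-bis(methoxymethoxy)-4-[2-(methoxymethoxy)benzyl]benzene F3.
- Bromine–lithium exchange (n-BuLi, THF, −78 °C) and a DMF quench give 6-methoxy-2,4-bis(methoxymethoxy)-3-[2-(methoxymethoxy)benzyl]benzaldehyde F4.
- HCl in MeOH then removes the three MOM groups, and the fallback comes back to the route at 11, bypassing 9, 10 and step 5.

## Further compounds

F1 | step 9 | (E)-tributyl(2-phenylethenyl)stannane | CCCC[Sn](CCCC)(CCCC)/C=C/c1ccccc1
F2 | step 10 | (±)-7-hydroxy-8-(2-hydroxybenzyl)-5-methoxyflavanone | COc1cc(O)c(Cc2ccccc2O)c3OC(c4ccccc4)CC(=O)c13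
F3 | step 4 | 2-bromo-1-methoxy-3,5-bis(methoxymethoxy)-4-[2-(methoxymethoxy)benzyl]benzene | COCOc1cc(OC)c(Br)c(OCOC)c1Cc1ccccc1OCOC
F4 | step 4 | 6-methoxy-2,4-bis(methoxymethoxy)-3-[2-(methoxymethoxy)benzyl]benzaldehyde | COCOc1cc(OC)c(C=O)c(OCOC)c1Cc1ccccc1OCOC
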